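**Plan**

- Cuts: the twelve O–benzyl bonds first. Then, at C4 of the top (epiafzelechin) unit, both aryl–carbon bonds at once: C4–C4a (ring C of the top unit) and C4–C8 of the middle unit. This leads back to an open-chain α-benzyloxy-β-aryloxy aldehyde and the benzylated epicatechin-(4β→8)-catechin dimer, which is cut at its own C4–C8 bond into the two natural monomers.
- Enabling feature: C4 of the top unit is a diarylmethine carbon held between two phloroglucinol-type rings (its own ring A through C4a, and ring A of the middle unit through C8), so at the aldehyde oxidation level it can be arylated twice. C4a lies ortho to the ether oxygen O1, ortho/para to the C5 and C7 oxygens, and six atoms from the carbonyl carbon.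
- Forward: the dimer comes from (−)-epicatechin and (+)-catechin (benzylation, DDQ oxidation at C4, Lewis-acid coupling). The aldehyde comes from an Evans syn-glycolate aldol, reduction, silylation, palladium-catalysed O-arylation, desilylation and oxidation.
- Rings: all rings of the two lower units come from the chiral pool. Ring C of the top unit is the only ring made; it closes in the key step, which forms the upper interflavan bond in the same flask, and hydrogenolysis ends the route.
- Stereochemistry: C2/C3 of the two lower units come from the chiral pool. C2/C3 of the top unit come from the oxazolidinone-controlled syn aldol (O1–aryl bond made with retention at C2). Both C4 centres arise by anti addition to 2,3-cis flavan-4-yl cations (3,4-trans, 4β).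

Key step: step 12

Remark: the target is read as epiafzelechin-(4β→8)-epicatechin-(4β→8)-catechin (all C2 R; top and middle units 2,3-cis-3,4-trans, lower unit 2,3-trans); flavan numbering (O1, C2, C3, C4, C4a … C8a) is used for ring positions.

**Route**

Step 1
Reactants: 1 (−)-epicatechin
Product: 2 5,7,3',4'-tetra-O-benzyl-(−)-epicatechin
Conditions: BnBr (4.4 equiv), K2CO3, DMF, 0 °C → rt
Reagents that add atoms: benzyl bromide, BrCc1ccccc1
Why: Williamson etherification with a carbonate base should alkylate the four phenolic hydroxyls only and leave the aliphatic C3–OH and both stereocentres untouched.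

Step 2
Reactants: 2 5,7,3',4'-tetra-O-benzyl-(−)-epicatechin
Product: 3 (2R,3R,4S)-5,7-bis(benzyloxy)-2-[3,4-bis(benzyloxy)phenyl]-4-(2-ethoxyethoxy)chroman-3-ol
Conditions: DDQ (2 equiv), 2-ethoxyethanol (5 equiv), CH2Cl2, rt
Reagents that add atoms: 2-ethoxyethanol, CCOCCO
Why: DDQ benzylic oxidation (hydride abstraction at C4, activated by O1 and the 5,7-dialkoxy ring A) should give the C4 cation, which the alcohol traps on the face opposite the 2-aryl group; the new C4 configuration is erased again in step 4.

Step 3
Reactants: 4 (+)-catechin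
Product: 5 5,7,3',4'-tetra-O-benzyl-(+)-catechin
Conditions: BnBr (4.4 equiv), K2CO3, DMF, 0 °C → rt
Reagents that add atoms: benzyl bromide, BrCc1ccccc1
Why: Williamson etherification of the four phenols as in step 1; no stereocentre is involved.

Step 4
Reactants: 3 (2R,3R,4S)-4-(2-ethoxyethoxy) electrophile; 5 5,7,3',4'-tetra-O-benzyl-(+)-catechin (3 equiv)
Product: 6 5,7,3',4'-tetra-O-benzyl-epicatechin-(4β→8)-5,7,3',4'-tetra-O-benzyl-catechin (octa-O-benzyl procyanidin B1)
Conditions: TMSOTf (0.2 equiv), CH2Cl2, −78 °C; Et3N quench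
Reagents that add atoms: none
Why: Lewis-acid Friedel–Crafts alkylation of a flavan-3-ol by a flavan-4-yl cation (the standard interflavan coupling) should link C4 to the more accessible C8 of 5; the arene adds anti to the pseudo-axial 3-OH of the 2,3-cis cation, which sets 4β (3,4-trans), and the excess of 5 suppresses chain growth.

Step 5
Reactants: 7 (S)-4-benzyloxazolidin-2-one; 8 (benzyloxy)acetyl chloride
Product: 9 (S)-4-benzyl-3-[(benzyloxy)acetyl]oxazolidin-2-one
Conditions: Et3N, DMAP (cat.), CH2Cl2, 0 °C → rt
Reagents that add atoms: none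
Why: DMAP-catalysed N-acylation of the oxazolidinone with the acid chloride is a standard entry to glycolate imides and does not touch the auxiliary stereocentre.

Step 6
Reactants: 9 (S)-4-benzyl-3-[(benzyloxy)acetyl]oxazolidin-2-one; 10 4-(benzyloxy)benzaldehyde
Product: 12 (S)-4-benzyl-3-[(2S,3R)-2-(benzyloxy)-3-[4-(benzyloxy)phenyl]-3-hydroxypropanoyl]oxazolidin-2-one, via Z-boron enolate 11 (not isolated)
Conditions: Bu2BOTf, Et3N, CH2Cl2, −78 → 0 °C; then 10, −78 → 0 °C; then pH 7 buffer, MeOH, 30% H2O2, 0 °C
Reagents that add atoms: none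
Why: Evans syn-glycolate aldol: the Z-boron enolate reacts through a closed Zimmerman–Traxler transition state on the enolate face not shielded by the auxiliary benzyl group, which should set both new centres as the (2S,3R) syn adduct (the future C3 and C2 of the top unit).

Step 7
Reactants: 12 syn-aldol adduct
Product: 13 (1R,2R)-2-(benzyloxy)-1-[4-(benzyloxy)phenyl]propane-1,3-diol
Conditions: LiBH4, MeOH (1 equiv), THF, 0 °C
Reagents that add atoms: none
Why: Reductive cleavage of the N-acyloxazolidinone with LiBH4 should give the primary alcohol and release the auxiliary without touching either stereocentre.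

Step 8
Reactants: 13 (1R,2R)-diol
Product: 14 (1R,2R)-2-(benzyloxy)-1-[4-(benzyloxy)phenyl]-3-[(triisopropylsilyl)oxy]propan-1-ol
Conditions: TIPSCl, imidazole, DMF, 0 °C → rt
Reagents that add atoms: triisopropylsilyl chloride, CC(C)[Si](Cl)(C(C)C)C(C)C
Why: Silylation should select the primary over the hindered secondary benzylic hydroxyl, and the triisopropylsilyl group is chosen because it resists O→O migration under the basic conditions of step 9.

Step 9
Reactants: 14 mono-silylated diol; 15 1,3-bis(benzyloxy)-5-bromobenzene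
Product: 16 {(2R,3R)-2-(benzyloxy)-3-[4-(benzyloxy)phenyl]-3-[3,5-bis(benzyloxy)phenoxy]propoxy}tri(propan-2-yl)silane
Conditions: [Pd(allyl)Cl]2 (1.5 mol %), RockPhos (4 mol %), Cs2CO3, toluene, 90 °C
Reagents that add atoms: none
Why: Palladium-catalysed C–O cross-coupling of a secondary alcohol (Buchwald–Hartwig etherification) forms the O–C(aryl) bond, so the carbinol centre is retained; the bulky biaryl phosphine should favour C–O reductive elimination over β-hydride elimination.

Step 10
Reactants: 16 silyl ether
Product: 17 (2R,3R)-2-(benzyloxy)-3-[4-(benzyloxy)phenyl]-3-[3,5-bis(benzyloxy)phenoxy]propan-1-ol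
Conditions: Bu4NF, THF, 0 °C → rt
Reagents that add atoms: none
Why: Fluoride-mediated desilylation should free the primary alcohol without affecting the benzyl and aryl ethers or the stereocentres.

Step 11
Reactants: 17 primary alcohol
Product: 18 (2S,3R)-2-(benzyloxy)-3-[4-(benzyloxy)phenyl]-3-[3,5-bis(benzyloxy)phenoxy]propanal
Conditions: Dess–Martin periodinane, NaHCO3, CH2Cl2, 0 °C → rt; used crude
Reagents that add atoms: none
Why: Buffered Dess–Martin oxidation is non-basic, so the α-benzyloxy aldehyde should form without α-epimerisation or β-elimination of the aryloxy group.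

Step 12
Reactants: 18 aldehyde; 6 octa-O-benzyl procyanidin B1 (1.5 equiv)
Product: 20 3,5,7,4'-tetra-O-benzyl-epiafzelechin-(4β→8)-5,7,3',4'-tetra-O-benzyl-epicatechin-(4β→8)-5,7,3',4'-tetra-O-benzyl-catechin, via flavan-4-ol 19 (not isolated)
Conditions: Yb(OTf)3 (0.3 equiv), 4 Å MS, CH2Cl2, −20 °C → rt; 18 added slowly to 6 and the catalyst
Reagents that add atoms: none
Why: Proposed new method: Yb(OTf)3 activates the aldehyde of 18, and the ring carbon ortho to the ether oxygen of its 3,5-bis(benzyloxy)phenyl ether (the future C4a, also ortho and para to the two benzyloxy groups) attacks it in an intramolecular Friedel–Crafts hydroxyalkylation to give flavan-4-ol 19; the same acid ionises 19 to the flavan-4-yl cation (stabilised by O1 and the C5 and C7 oxygens), which C8 of the upper unit of 6 captures, water being the only by-product. The closest known reaction types are the acid-mediated cyclisation of 3-aryloxypropanals and their acetals to chroman-4-ols, the Lewis-acid coupling of C4-oxygenated benzylated flavans with monomeric and dimeric flavan-3-ol nucleophiles, and the Friedel–Crafts diarylation of aldehydes; their union in one flask on a flavan has not been shown. Ring C of the top unit closes in 6-exo-trig mode on the activated C=O, with the nucleophilic aryl C=C bond inside the new ring. The new C4 stereocentre is set in the capture step: the 2,3-cis cation adopts a half-chair with the 2-aryl group equatorial and the 3-benzyloxy group pseudo-axial, and the arene adds anti to that group (3,4-trans, 4β), as 2,3-cis flavan-4-yl cations generally do, while C2 and C3 are not touched under the non-basic conditions. The step needs ring closure before any intermolecular event, attack at C8 of the upper unit of 6 and no chain growth; the six-membered tether onto a symmetric, triply oxygen-activated ring (both ortho positions equivalent), the blocked C8 of the lower unit together with the two benzyloxy groups flanking each C6, and slow addition of 18 to an excess of 6 should secure these, and reversible hemiacetal formation with the free 3-OH groups of 6 funnels into the same cation.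

Step 13
Reactants: 20 dodeca-O-benzyl trimer
Product: 21 epiafzelechin-(4β→8)-epicatechin-(4β→8)-catechin (CNP0158921.1)
Conditions: H2 (1 atm), Pd(OH)2/C, THF/MeOH/H2O, rt
Reagents that add atoms: none
Why: Hydrogenolysis over Pd(OH)2/C should cleave the eleven aryl benzyl ethers and the one aliphatic benzyl ether at O3 of the top unit under neutral conditions that leave the interflavan bonds, the ring C ethers and all eight stereocentres intact.

**Compound list**

1 | (−)-epicatechin, (2R,3R)-2-(3,4-dihydroxyphenyl)chromane-3,5,7-triol | Oc1cc(O)c2c(c1)O[C@H](c1ccc(O)c(O)c1)[C@H](O)C2 | starting material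
2 | 5,7,3',4'-tetra-O-benzyl-(−)-epicatechin | c5ccccc5COc1cc(OCc5ccccc5)c2c(c1)O[C@H](c1ccc(OCc5ccccc5)c(OCc5ccccc5)c1)[C@H](O)C2 | intermediate
3 | (2R,3R,4S)-5,7-bis(benzyloxy)-2-[3,4-bis(benzyloxy)phenyl]-4-(2-ethoxyethoxy)chroman-3-ol | c5ccccc5COc1ccc(cc1OCc5ccccc5)[C@H]2Oc3cc(OCc5ccccc5)cc(OCc5ccccc5)c3[C@H](OCCOCC)[C@H]2O | intermediate
4 | (+)-catechin, (2R,3S)-2-(3,4-dihydroxyphenyl)chromane-3,5,7-triol | Oc1cc(O)c2c(c1)O[C@H](c1ccc(O)c(O)c1)[C@@H](O)C2 | starting material
5 | 5,7,3',4'-tetra-O-benzyl-(+)-catechin | c5ccccc5COc1cc(OCc5ccccc5)c2c(c1)O[C@H](c1ccc(OCc5ccccc5)c(OCc5ccccc5)c1)[C@@H](O)C2 | intermediate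
6 | octa-O-benzyl procyanidin B1 (benzylated epicatechin-(4β→8)-catechin, both 3-OH free) | c5ccccc5COc1ccc(cc1OCc5ccccc5)[C@H]2Oc3cc(OCc5ccccc5)cc(OCc5ccccc5)c3[C@H](c3c(OCc5ccccc5)cc(OCc5ccccc5)c4c3O[C@H](c3ccc(OCc5ccccc5)c(OCc5ccccc5)c3)[C@@H](O)C4)[C@H]2O | intermediate
7 | (S)-4-benzyloxazolidin-2-one | O=C1OC[C@H](Cc2ccccc2)N1 | starting material
8 | (benzyloxy)acetyl chloride | ClC(=O)COCc1ccccc1 | starting material
9 | (S)-4-benzyl-3-[(benzyloxy)acetyl]oxazolidin-2-one | O=C1OC[C@H](Cc2ccccc2)N1C(=O)COCc1ccccc1 | intermediate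
10 | 4-(benzyloxy)benzaldehyde | O=Cc1ccc(OCc2ccccc2)cc1 | starting material
11 | dibutylboron Z-enolate of 9 | CCCCB(CCCC)O/C(=C\OCc1ccccc1)N1[C@@H](Cc2ccccc2)COC1=O | intermediate
12 | (S)-4-benzyl-3-[(2S,3R)-2-(benzyloxy)-3-[4-(benzyloxy)phenyl]-3-hydroxypropanoyl]oxazolidin-2-one | O=C1OC[C@H](Cc2ccccc2)N1C(=O)[C@@H](OCc1ccccc1)[C@H](O)c1ccc(OCc2ccccc2)cc1 | intermediate
13 | (1R,2R)-2-(benzyloxy)-1-[4-(benzyloxy)phenyl]propane-1,3-diol | OC[C@@H](OCc1ccccc1)[C@H](O)c1ccc(OCc2ccccc2)cc1 | intermediate
14 | (1R,2R)-2-(benzyloxy)-1-[4-(benzyloxy)phenyl]-3-[(triisopropylsilyl)oxy]propan-1-ol | CC(C)[Si](OC[C@@H](OCc1ccccc1)[C@H](O)c1ccc(OCc2ccccc2)cc1)(C(C)C)C(C)C | intermediate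
15 | 1,3-bis(benzyloxy)-5-bromobenzene | Brc1cc(OCc2ccccc2)cc(OCc2ccccc2)c1 | starting material
16 | {(2R,3R)-2-(benzyloxy)-3-[4-(benzyloxy)phenyl]-3-[3,5-bis(benzyloxy)phenoxy]propoxy}tri(propan-2-yl)silane | CC(C)[Si](OC[C@@H](OCc1ccccc1)[C@H](Oc1cc(OCc2ccccc2)cc(OCc2ccccc2)c1)c1ccc(OCc2ccccc2)cc1)(C(C)C)C(C)C | intermediate
17 | (2R,3R)-2-(benzyloxy)-3-[4-(benzyloxy)phenyl]-3-[3,5-bis(benzyloxy)phenoxy]propan-1-ol | OC[C@@H](OCc1ccccc1)[C@H](Oc1cc(OCc2ccccc2)cc(OCc2ccccc2)c1)c1ccc(OCc2ccccc2)cc1 | intermediate
18 | (2S,3R)-2-(benzyloxy)-3-[4-(benzyloxy)phenyl]-3-[3,5-bis(benzyloxy)phenoxy]propanal | O=C[C@@H](OCc1ccccc1)[C@H](Oc1cc(OCc2ccccc2)cc(OCc2ccccc2)c1)c1ccc(OCc2ccccc2)cc1 | intermediate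
19 | (2R,3R)-3,5,7-tris(benzyloxy)-2-[4-(benzyloxy)phenyl]chroman-4-ol (either C4 epimer) | c5ccccc5COc1ccc(cc1)[C@H]2Oc3cc(OCc5ccccc5)cc(OCc5ccccc5)c3C(O)[C@H]2OCc5ccccc5 | intermediate
20 | dodeca-O-benzyl trimer: 3,5,7,4'-tetra-O-benzyl-epiafzelechin-(4β→8)-5,7,3',4'-tetra-O-benzyl-epicatechin-(4β→8)-5,7,3',4'-tetra-O-benzyl-catechin | c5ccccc5COc1ccc(cc1)[C@H]2Oc3cc(OCc5ccccc5)cc(OCc5ccccc5)c3[C@H](c3c(OCc5ccccc5)cc(OCc5ccccc5)c4c3O[C@H](c3ccc(OCc5ccccc5)c(OCc5ccccc5)c3)[C@H](O)[C@H]4c3c(OCc5ccccc5)cc(OCc5ccccc5)c4c3O[C@H](c3ccc(OCc5ccccc5)c(OCc5ccccc5)c3)[C@@H](O)C4)[C@H]2OCc5ccccc5 | intermediate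
21 | epiafzelechin-(4β→8)-epicatechin-(4β→8)-catechin (CNP0158921.1) | Oc1ccc([C@H]2Oc3cc(O)cc(O)c3[C@H](c3c(O)cc(O)c4c3O[C@H](c3ccc(O)c(O)c3)[C@H](O)[C@H]4c3c(O)cc(O)c4c3O[C@H](c3ccc(O)c(O)c3)[C@@H](O)C4)[C@H]2O)cc1 | target

**Step count and risks**

Total steps: 13. Longest linear sequence: 9 steps (steps 5–13, from 7 and 8 to 21).

Steps most likely to fail:

1. Step 12 (proposed new method). The flavan-4-yl cation formed after ring closure may be consumed by a second molecule of 18 or by the product (chain growth) faster than by 6, or the dimer may not tolerate the acid strength that the aldehyde cyclisation needs. The fallback separates the two events with known chemistry; it sets out from 18 and comes back at 20. Aldehyde 18 is treated alone with excess 2-ethoxyethanol and catalytic camphorsulfonic acid over 4 Å MS in CH2Cl2. The hemiacetal-derived oxocarbenium ion should cyclise onto the aryl ether ring (the first stage of the classical chroman synthesis from aryloxypropanal acetals), and the excess alcohol recaptures the C4 cation to give the bench-stable (2R,3R,4S)-3,5,7-tris(benzyloxy)-2-[4-(benzyloxy)phenyl]-4-(2-ethoxyethoxy)chromane F1, an analogue of 3. F1 is then coupled with excess 6 under TMSOTf in CH2Cl2 at −78 °C exactly as in step 4 to give 20.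

2. Step 9. β-Hydride elimination from the hindered benzylic palladium alkoxide (ketone formation, and erosion of the carbinol centre if the ketone is reduced back) may outrun C–O reductive elimination. The fallback forms the same O–aryl bond by nucleophilic aromatic substitution, which also retains the carbinol centre; it sets out from 14 and comes back at 16. The sodium alkoxide of 14 (NaH, DMF, 0 °C → rt) is arylated with excess 1,3,5-trifluorobenzene to give {(2R,3R)-2-(benzyloxy)-3-[4-(benzyloxy)phenyl]-3-(3,5-difluorophenoxy)propoxy}tri(propan-2-yl)silane F2. Its two remaining fluorides are then displaced by sodium benzyl oxide (BnOH, NaH, N-methylpyrrolidone, about 100 °C) to give 16.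

3. Step 1. Under base, the ring-C ether of epicatechin can open reversibly through the 4'-phenoxide (epimerisation at C2), and the phloroglucinol ring can be C-benzylated. The fallback reaches the same compound by inversion at C3 of the catechin series; it sets out from 5 and comes back at 2. Alcohol 5 is oxidised with Dess–Martin periodinane in CH2Cl2 to (2R)-5,7-bis(benzyloxy)-2-[3,4-bis(benzyloxy)phenyl]chroman-3-one F3. Reduction with Li(s-Bu)3BH and LiBr in THF at −78 °C should deliver hydride to the face opposite the 2-aryl group and give the 2,3-cis alcohol 2.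

Further compounds
F1 | step 12 | (2R,3R,4S)-3,5,7-tris(benzyloxy)-2-[4-(benzyloxy)phenyl]-4-(2-ethoxyethoxy)chromane | c5ccccc5COc1ccc(cc1)[C@H]2Oc3cc(OCc5ccccc5)cc(OCc5ccccc5)c3[C@H](OCCOCC)[C@H]2OCc5ccccc5
F2 | step 9 | {(2R,3R)-2-(benzyloxy)-3-[4-(benzyloxy)phenyl]-3-(3,5-difluorophenoxy)propoxy}tri(propan-2-yl)silane | CC(C)[Si](OC[C@@H](OCc1ccccc1)[C@H](Oc1cc(F)cc(F)c1)c1ccc(OCc2ccccc2)cc1)(C(C)C)C(C)C
F3 | step 1 | (2R)-5,7-bis(benzyloxy)-2-[3,4-bis(benzyloxy)phenyl]chroman-3-one | c5ccccc5COc1cc(OCc5ccccc5)c2c(c1)O[C@H](c1ccc(OCc5ccccc5)c(OCc5ccccc5)c1)C(=O)C2
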